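A small charge of L goes into this flask: counted as a fraction of the Z charged, L stands at 120%. Z takes L once to give the mono adduct and again to give G, the bis adduct, so each G holds two L.

common to all: Z 0.12 M

| flask | L | temperature | remark | time |
|---|---|---|---|---|
| noon | 0.144 M | 60 °C | the very flask that is asked about, followed so far |  |
| autumn | 0.22 M | 66 °C | run made earlier |  |
| flask | 0.144 M | 60 °C |  | 6.0 h |

| run | time / min | G / % | Z / % |
|---|---|---|---|
| noon | 40.0 | 24.5 | 19.6 |
| noon | 80.0 | 32.2 | 16.5 |
| noon | 120 | 36.3 | 16.2 |
| noon | 150 | 36.0 | 15.9 |
| noon | 180 | 37.0 | 14.3 |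
| noon | 240 | 36.4 | 14.6 |
| autumn | 2.50 | 4.7 | 59.8 |
| autumn | 4.00 | 6.4 | 46.6 |
| autumn | 8.00 | 14.9 | 29.0 |
| autumn | 12.0 | 22.1 | 19.9 |
| autumn | 20.0 | 34.3 | 14.0 |
| autumn | 30.0 | 40.7 | 11.6 |

(readings scatter by 1 percentage point)

- Sunday's: at 6.0 h take out 90% of the G then present, then wait 2.0 h
- Wednesday's: at 6.0 h add L, 50.0% of the amount charged, then wait 2.0 h
- Saturday's: change nothing and wait 2.0 h more
- Friday's: at 6.0 h raise the temperature by 10 K, then wait 2.0 h

1. G, in percent of the Z first charged, at 6.0 h
2. the remedy with the largest gain of G, or "none" below 2 percentage points (Sunday's / Wednesday's / Saturday's / Friday's / none)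
3. G present, with what was taken out counted in, in percent of the Z first charged, after Wednesday's
4. G present, with what was taken out counted in, in percent of the Z first charged, after Saturday's

- removed G is counted in
- the earlier runs were read with a standard deviation of 1 percentage point
- additions bring no volume worth counting

We call the cover, 60.0% here, the L charged over the L needed to turn each Z into G, at two L per G. At this cover L is the limiting reagent of the noon flask, and the noon table can test that.

If Z leaves by taking one L and each G holds a second, and nothing else takes Z or L, then Z gone plus G counts the L spent; we use this as an assumption, not a balance. Reading down the noon table, this count is 105% at 40.0 min, 120% at 120 min and 122% at 240 min, against the 120% charged. G reads 36.3% in the row where the count meets the charge and 36.4% in the last row, a step within the scatter of 1 percentage point.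

The autumn run, warmer and at cover 91.7%, passes that count, reaching 129% at 30.0 min, with G going from 34.3% to 40.7% over its last two rows.

So we expect the noon flask to hold its late mean, G near 36.4%, at 6.0 h. Of the remedies, we expect a gain from Wednesday's, which raises the cover to 90.0%.

The forecast gives 36.6% now, 36.8% after Saturday's, and Wednesday's as best at 71%, holding that “the flask has simply run out of L”.

The flask gives 36.1% now and 36.1% after Saturday's. Wednesday's is best, with a gain of 18 points, reaching 54.6%.

    Z + L → E + X (k = 0.500 L mol⁻¹ min⁻¹, Ea = 65.0 kJ mol⁻¹)
    L + E → G + X (k = 0.290 L mol⁻¹ min⁻¹, Ea = 60.0 kJ mol⁻¹)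
    Q ⇌ X, rate k3*(cs3 - [X]) while solid is left; crystals form when [X] > cs3 (solubility = 0.0860 M, k = 0.900 min⁻¹)
    L + G → J (k = 0.0600 L mol⁻¹ min⁻¹, Ea = 55.0 kJ mol⁻¹)
    Z ⇌ D (K = 0.710, k = 0.0320 min⁻¹, Ea = 104 kJ mol⁻¹, ΔH = −36.0 kJ mol⁻¹)
    (constants at 60 °C)

In the flask, the half-life of L by Z + L → E + X at 9.56 min is 25 min, far shorter than the 6.0 h of the run, and at 360 min 0.012% of the L charged is left beside 14% of the Z, as a cover of 60.0% leads us to expect. The half-life of G by L + G → J, at the concentrations as charged, is 80 min, also shorter than 6.0 h, and J is a second sink for L that the cover doesn't count. At 360 min the flask holds 10.2% of D, which carries no L although its Z counts as gone, and 4.27% of J, which carries a third L, so our count of Z gone plus G errs in opposite directions and its meeting the charge was no proof. A neighbour charged with 0.048 M of Z has cover 150%, and there the roles turn: 0.41% of the Z is left, beside 19% of the L.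

The readings come from a simulation on assumed constants; noise was put on by code.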